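**Assumptions (one line each)**
- The target SMILES is a (2S)-flavanone. Its B ring is 4'-OMe, 3'-[(E)-3-hydroxy-3-methylbut-1-enyl] and 5'-prenyl.
- 3-Bromo-4-hydroxybenzaldehyde, 2,4,6-trihydroxyacetophenone, NIS, MeI, 2-methylbut-3-en-2-ol, prenyl-SnBu3 and the catalyst 9-amino-9-deoxy-epi-quinine are commercial.
- Achiral bases, ligands, acids and solvents are not numbered. The chiral catalyst is numbered.
- The epi-quinine-derived catalyst is assumed to give the (2S) sense of induction. If it gave (R), the quinidine-derived pseudoenantiomer would be used.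

## Retrosynthetic overview
1. The (2S)-flavanone comes from an enantioselective, catalyst-controlled 6-endo intramolecular oxa-Michael cyclization of an open 2'-hydroxychalcone. This forms the only ring and sets the only stereocenter, and it is the last step.
2. The chalcone comes from a Claisen–Schmidt condensation of 2,4,6-trihydroxyacetophenone with a fully decorated B-ring aldehyde.
3. The aldehyde comes from 3-bromo-4-hydroxybenzaldehyde by iodination, O-methylation, a chemoselective Heck reaction at C–I with 2-methylbut-3-en-2-ol, then Stille prenylation at C–Br.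

## Route

**Step 1**
Reactants: 1 (3-bromo-4-hydroxybenzaldehyde); 2 (N-iodosuccinimide)
Product: 3 (3-bromo-4-hydroxy-5-iodobenzaldehyde)
Conditions: NIS (1.1 equiv), cat. TFA, MeCN, 25 °C, 6 h
Reagents that add atoms: NIS, O=C1CCC(=O)N1I
Why: Electrophilic aromatic iodination goes ortho to the activating OH at the only free ortho position (C5), and there is no alkene yet to interfere.

**Step 2**
Reactants: 3; 4 (iodomethane)
Product: 5 (3-bromo-5-iodo-4-methoxybenzaldehyde)
Conditions: MeI (2 equiv), K2CO3, DMF, 25 °C, 4 h
Reagents that add atoms: MeI, CI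
Why: Williamson O-methylation of the acidic, electron-poor phenol leaves the aldehyde and both aryl halides untouched.

**Step 3**
Reactants: 5; 6 (2-methylbut-3-en-2-ol)
Product: 7 (3-bromo-5-[(E)-3-hydroxy-3-methylbut-1-en-1-yl]-4-methoxybenzaldehyde)
Conditions: 6 (1.5 equiv), Pd(OAc)2 (3 mol%), Bu4NCl, NaHCO3, DMF, 70 °C, 12 h
Reagents that add atoms: 2-methylbut-3-en-2-ol, C=CC(C)(C)O
Why: Mizoroki–Heck coupling (Jeffery conditions) is chemoselective for the weaker C–I bond at this mild temperature and leaves C–Br intact. Syn-carbopalladation then β-H elimination gives the (E)-styryl tertiary carbinol, which has no carbinol H to isomerize to a ketone.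

**Step 4**
Reactants: 7; 8 (tributyl(3-methylbut-2-en-1-yl)stannane)
Product: 9 (3-[(E)-3-hydroxy-3-methylbut-1-en-1-yl]-4-methoxy-5-(3-methylbut-2-en-1-yl)benzaldehyde)
Conditions: 8 (1.5 equiv), Pd(PPh3)4 (5 mol%), LiCl, DMF, 90 °C, 12 h; KF work-up
Reagents that add atoms: prenyl-SnBu3, CCCC[Sn](CCCC)(CCCC)CC=C(C)C
Why: In Stille coupling of an allylstannane, reductive elimination from the η3-prenyl-Pd intermediate occurs at the less hindered terminus, giving the linear (normal) prenylarene. The free tertiary alcohol, aldehyde and E-alkene are tolerated.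

**Step 5**
Reactants: 9; 10 (2,4,6-trihydroxyacetophenone)
Product: 11 ((E)-1-(2,4,6-trihydroxyphenyl)-3-{3-[(E)-3-hydroxy-3-methylbut-1-enyl]-4-methoxy-5-prenylphenyl}prop-2-en-1-one)
Conditions: KOH (6 equiv), EtOH/H2O, 40 °C, 48 h, N2; then pH 5 with aq. citric acid, 0 °C
Reagents that add atoms: 2,4,6-trihydroxyacetophenone, CC(=O)c1c(O)cc(O)cc1O
Why: Claisen–Schmidt (aldol) condensation proceeds through the enolate of the polyphenolate. The anionic chalcone cannot cyclize in base, so the mild quench to pH 5 gives the achiral open chalcone and spares the acid-labile tertiary allylic alcohol.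

**Step 6**
Reactants: 11; 12 (9-amino-9-deoxy-epi-quinine, chiral organocatalyst)
Product: 13 ((2S)-5,7-dihydroxy-4'-methoxy-3'-[(E)-3-hydroxy-3-methylbut-1-enyl]-5'-prenylflavanone, the target)
Conditions: 12 (20 mol%), 2-fluorobenzoic acid (40 mol%), CH2Cl2/toluene 1:1, 25 °C, 72 h, stop at about 85% conversion; SiO2 chromatography
Reagents that add atoms: none (isomerization)
Why: Proposed new method: the ammonium carboxylate of 12 activates the enone of the unprotected 2',4',6'-trihydroxychalcone by reversible iminium and H-bond activation. The weakly basic 2-fluorobenzoate cannot deprotonate the 4'-OH, so the substrate does not collapse to an unreactive vinylogous phenolate, which is what defeats simple base catalysts here. The quinuclidinium–carboxylate ion pair delivers the 2'-OH to one enone face in a 6-endo-trig oxa-Michael addition that sets C2 as (S), and hydrolysis or turnover releases the flavanone. The closest known reaction type is cinchona primary-amine and thiourea catalyzed intramolecular oxa-Michael cyclization of simple 2'-hydroxychalcones. Mildly acidic conditions and stopping short of full conversion limit retro-Michael erosion of ee.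

## Compound list
1 | 3-bromo-4-hydroxybenzaldehyde | O=Cc1ccc(O)c(Br)c1 | starting material
2 | N-iodosuccinimide | O=C1CCC(=O)N1I | starting material (reagent)
3 | 3-bromo-4-hydroxy-5-iodobenzaldehyde | O=Cc1cc(Br)c(O)c(I)c1 | intermediate
4 | iodomethane | CI | starting material (reagent)
5 | 3-bromo-5-iodo-4-methoxybenzaldehyde | O=Cc1cc(Br)c(OC)c(I)c1 | intermediate
6 | 2-methylbut-3-en-2-ol | C=CC(C)(C)O | starting material
7 | 3-bromo-5-[(E)-3-hydroxy-3-methylbut-1-enyl]-4-methoxybenzaldehyde | O=Cc1cc(Br)c(OC)c(/C=C/C(C)(C)O)c1 | intermediate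
8 | tributyl(3-methylbut-2-en-1-yl)stannane | CCCC[Sn](CCCC)(CCCC)CC=C(C)C | starting material
9 | 3-[(E)-3-hydroxy-3-methylbut-1-enyl]-4-methoxy-5-prenylbenzaldehyde | O=Cc1cc(/C=C/C(C)(C)O)c(OC)c(CC=C(C)C)c1 | intermediate
10 | 2,4,6-trihydroxyacetophenone | CC(=O)c1c(O)cc(O)cc1O | starting material
11 | (E)-2',4',6'-trihydroxychalcone bearing the B ring of 9 | O=C(/C=C/c1cc(/C=C/C(C)(C)O)c(OC)c(CC=C(C)C)c1)c1c(O)cc(O)cc1O | intermediate
12 | 9-amino-9-deoxy-epi-quinine (commercial organocatalyst, not incorporated into the product) | COC1=CC2=C(C=CN=C2C=C1)[C@@H]([C@@H]3C[C@@H]4CCN3C[C@@H]4C=C)N | starting material (catalyst)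
13 | (2S)-5,7-dihydroxy-4'-methoxy-3'-[(E)-3-hydroxy-3-methylbut-1-enyl]-5'-prenylflavanone | COc1c(/C=C/C(C)(C)O)cc([C@@H]2CC(=O)c3c(O)cc(O)cc3O2)cc1CC=C(C)C | target

Atom check: 9 (C18H24O3) + 10 (C8H8O4) − H2O gives 11 (C26H30O6). Step 6 is an isomerization of 11 to 13 (C26H30O6).

**Total step count:** 6
**Longest linear sequence:** 6 (1 → 3 → 5 → 7 → 9 → 11 → 13)

## Three steps most likely to fail
1. **Step 6 (proposed new step):** The chelated, fully phenolic chalcone may not engage the primary-amine catalyst, or reversible ring opening may erode the ee.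
   - Fallback (known chemistry): cyclize 11 to racemic 13 with NaOAc in EtOH at 60 °C, then isolate the (2S) enantiomer by preparative chiral-phase HPLC.
2. **Step 5:** Unprotected phloroacetophenone may give low yields, or racemic flavanone may form during the quench.
   - Fallback: use 4',6'-bis-MOM-2'-hydroxyacetophenone (from 10 with MOMCl and DIPEA) in a standard Claisen–Schmidt condensation. Cyclize the resulting chalcone with a known cinchona-thiourea oxa-Michael catalyst, then remove the MOM groups with ZnBr2/n-PrSH.
3. **Step 4:** The Stille coupling may give the branched (1,1-dimethylallyl) isomer or low conversion at the hindered C–Br.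
   - Fallback: Suzuki coupling of 7 with allyl-Bpin (Pd(dppf)Cl2, K3PO4), then cross-metathesis of the allylarene with 2-methyl-2-butene (Hoveyda–Grubbs II) to install the prenyl group.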